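**Strategy.** Germacrane numbering is used (C1 ketone, C2=C3, bridging O between C3 and C10, C4 methyl, C6 ester, C7=C11, C8=C9, C12 lactone carbonyl). The route rests on cutting the C9–C10 bond of the nine-membered ring O–C3–C4–C5–C6–C7–C8–C9–C10. It exploits C10, the α-keto tertiary ether carbon shared by this ring and the furanone: a copper carbenoid at C10 is trapped by the C3 acetal oxygen of a bicyclic furfural acetal (eight-membered ring O–C3…C9, C6 oxygen as second acetal arm), and a [1,2]-Stevens shift moves C9 from oxygen to C10. One operation closes the oxolanone, enlarges the ring and relays C3 chirality to C10.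

Key step: step 12

Remark 1: the atom numbers C1–C13 are the germacrane numbers of the target and are kept for all intermediates.
Remark 2: (R)-TRIP is assumed to direct the crotylation of acrolein to the Re face, as for other aldehydes; otherwise the antipodal acid would be used.
Remark 3: C8 in 21 and 22 should form as a mixture of epimers (left undefined in the SMILES); it becomes trigonal in step 16.

**Furan fragment**

Step 1
Reactants: 1 3,4-dibromofuran
Product: 2 (4-bromofuran-3-yl)methanol
Conditions: n-BuLi (1.0 equiv), Et2O, −78 °C; CH2O (gas), −78 to 0 °C; aq. NH4Cl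
Reagents that add atoms: formaldehyde, C=O
Why: Bromine–lithium exchange of one of the two equivalent C–Br bonds gives a 3-furyllithium that is stable at −78 °C and is hydroxymethylated by formaldehyde; no stereocentre is formed.

Step 2
Reactants: 2 (4-bromofuran-3-yl)methanol
Product: 3 [(4-bromofuran-3-yl)methoxy](tert-butyl)diphenylsilane
Conditions: t-BuPh2SiCl, imidazole, CH2Cl2, 0 °C to rt
Reagents that add atoms: tert-butyl(chloro)diphenylsilane, CC(C)(C)[Si](Cl)(c1ccccc1)c1ccccc1
Why: Standard silyl ether formation; the bulky group also shields the neighbouring furan α-position in step 3.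

Step 3
Reactants: 3 [(4-bromofuran-3-yl)methoxy](tert-butyl)diphenylsilane
Product: 5 3-bromo-4-({[tert-butyl(diphenyl)silyl]oxy}methyl)-5-(trimethylsilyl)furan-2-carbaldehyde, via lithium hemiaminal alkoxide 4 (not isolated)
Conditions: LiN(iPr)2 (1.1 equiv), THF, −78 °C; DMF; then lithium 2,2,6,6-tetramethylpiperidide (1.3 equiv), −78 to −40 °C; Me3SiCl; aq. NH4Cl
Reagents that add atoms: N,N-dimethylformamide, CN(C)C=O; chlorotrimethylsilane, C[Si](C)(C)Cl
Why: Ortho-lithiation at the α-carbon acidified by the adjacent bromine and formylation with DMF give 4, which masks the aldehyde in situ while the remaining α-hydrogen is removed by the stronger non-nucleophilic amide and silylated (directed metalation with in situ protection).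

Step 4
Reactants: 5 3-bromo-4-({[tert-butyl(diphenyl)silyl]oxy}methyl)-5-(trimethylsilyl)furan-2-carbaldehyde
Product: 6 {[4-bromo-5-(dimethoxymethyl)-2-(trimethylsilyl)furan-3-yl]methoxy}(tert-butyl)diphenylsilane
Conditions: HC(OMe)3, PPTS (cat.), MeOH, rt
Reagents that add atoms: trimethyl orthoformate, COC(OC)OC
Why: Acid-catalysed acetalisation protects the aldehyde for step 8 and installs the acetal carbon (C9) needed in step 10.

**Chain fragment**

Step 5
Reactants: 7 acrolein; 8 (Z)-crotylboronic acid pinacol ester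
Product: 9 (3S,4S)-4-methylhexa-1,5-dien-3-ol
Conditions: (R)-TRIP [(R)-3,3'-bis(2,4,6-triisopropylphenyl)-1,1'-binaphthyl-2,2'-diyl hydrogen phosphate, 5 mol%], toluene, −30 °C; aq. NaHCO3
Reagents that add atoms: none
Why: Chiral phosphoric acid-catalysed crotylboration through a closed chair transition state: the (Z)-boronate gives the syn adduct and the catalyst selects the Re face of the aldehyde, setting C3 and C4 as (3S,4S).

Step 6
Reactants: 9 (3S,4S)-4-methylhexa-1,5-dien-3-ol
Product: 10 (3S,4S)-4-methylhexane-1,3,6-triol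
Conditions: 9-BBN (3.3 equiv), THF, 0 °C to rt; NaOH, H2O2
Reagents that add atoms: hydrogen peroxide, OO
Why: Anti-Markovnikov hydroboration–oxidation of both terminal alkenes (the free hydroxyl consumes one further equivalent of borane); the stereocentres are not touched.

Step 7
Reactants: 10 (3S,4S)-4-methylhexane-1,3,6-triol
Product: 11 2-[(2S,3S)-3-methyl-5-oxooxolan-2-yl]acetic acid
Conditions: TEMPO (20 mol%), PhI(OAc)2 (4.4 equiv), MeCN/H2O 1:1, rt
Reagents that add atoms: water, O
Why: Oxoammonium (TEMPO) oxidation is selective for primary alcohols: the C6 aldehyde is trapped by the C3 hydroxyl as a lactol and oxidised to the γ-lactone, and the C1 aldehyde hydrate is oxidised to the acid.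

**Main line**

Step 8
Reactants: 6 {[4-bromo-5-(dimethoxymethyl)-2-(trimethylsilyl)furan-3-yl]methoxy}(tert-butyl)diphenylsilane; 11 2-[(2S,3S)-3-methyl-5-oxooxolan-2-yl]acetic acid
Product: 12 (3S,4S)-6-[2-(dimethoxymethyl)-4-({[tert-butyl(diphenyl)silyl]oxy}methyl)-5-(trimethylsilyl)furan-3-yl]-3-hydroxy-4-methyl-6-oxohexanoic acid
Conditions: 6, n-BuLi, Et2O, −78 °C; then 11 + LiN(SiMe3)2 (1.0 equiv), THF, −78 °C; aq. NH4Cl, then citric acid
Reagents that add atoms: none
Why: Bromine–lithium exchange and acyl addition of the 3-furyllithium to the γ-lactone (the lithium carboxylate is inert at −78 °C); the tetrahedral alkoxide persists until work-up, which prevents double addition.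

Step 9
Reactants: 12 (3S,4S)-6-[2-(dimethoxymethyl)-4-({[tert-butyl(diphenyl)silyl]oxy}methyl)-5-(trimethylsilyl)furan-3-yl]-3-hydroxy-4-methyl-6-oxohexanoic acid
Product: 13 (3S,4S,6S)-6-[2-(dimethoxymethyl)-4-({[tert-butyl(diphenyl)silyl]oxy}methyl)-5-(trimethylsilyl)furan-3-yl]-3,6-dihydroxy-4-methylhexanoic acid
Conditions: RuCl(p-cymene)[(S,S)-TsNCH(Ph)CH(Ph)NH2] (2 mol%), HCO2Na, H2O/MeOH, 40 °C
Reagents that add atoms: none
Why: Asymmetric transfer hydrogenation of the heteroaryl alkyl ketone under catalyst control; the (S,S)-ligand should give the (S)-carbinol at C6, as for aryl alkyl ketones.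

Step 10
Reactants: 13 (3S,4S,6S)-6-[2-(dimethoxymethyl)-4-({[tert-butyl(diphenyl)silyl]oxy}methyl)-5-(trimethylsilyl)furan-3-yl]-3,6-dihydroxy-4-methylhexanoic acid
Product: 14 bicyclic acetal acid (acetal carbon C9 on furan C8 bonded to O–C3 and O–C6; CH2CO2H on C3; eight-membered ring O–C3–C4–C5–C6–C7–C8–C9)
Conditions: PPTS (cat.), benzene, 5 Å molecular sieves, 50 °C
Reagents that add atoms: none
Why: Thermodynamically controlled intramolecular transacetalisation (five-membered ring with the C6 oxygen, then the bridging seven-membered ring with the C3 oxygen, methanol taken up by the sieves); the new acetal centre C9 can only adopt the configuration of the cis-bridged bicycle.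

Step 11
Reactants: 14 bicyclic acetal acid
Product: 16 α-diazo ethyl ketone (C3–CH2–C(=O)–C(=N2)–CH3 on the bicyclic acetal), via mixed isobutyl carbonic anhydride 15 (not isolated)
Conditions: i-BuOCOCl, Et3N, THF, −20 °C; then CH3CHN2 (excess), Et2O, 0 °C
Reagents that add atoms: diazoethane, CC=[N+]=[N-]
Why: Acylation of diazoethane by the mixed anhydride (Arndt–Eistert-type diazo ketone synthesis) under conditions that spare the acetal and the silyl groups.

Step 12
Reactants: 16 α-diazo ethyl ketone
Product: 18 ring-expanded oxolan-3-one (O bridging C3 and C10 of the nine-membered ring; C6–O–C9 ether bridge retained; C4 on C3 and C9 on C10 cis), via bicyclic oxonium ylide 17 (not isolated)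
Conditions: Cu(CF3COCHCOCF3)2 (5 mol%), CH2Cl2, reflux, slow addition of 16
Reagents that add atoms: none
Why: The divalent copper complex decomposes the diazo ketone to a carbenoid at C10, which is attacked by the acetal oxygen on C3 to close the five-membered oxolanone ring as ylide 17; cleavage of the O–C9 acetal bond and recombination at C10 (Stevens [1,2]-shift through a tight radical or ion pair stabilised at C9 by the second acetal oxygen and the furan) then forms the C9–C10 bond. The closest known reaction type is the ring-expanding [1,2]-shift of oxonium ylides generated from cyclic acetals or benzylic ethers that carry a diazo ketone side chain. Ring closures: the oxolan-3-one by O–C10 bond formation (5-exo capture of the carbenoid), and the nine-membered ring O–C3–C4–C5–C6–C7–C8–C9–C10 by insertion of C10 into the O–C9 bond of the eight-membered ring O–C3–C4–C5–C6–C7–C8–C9 (one-atom ring expansion). The quaternary centre C10 is set by C3: C9 can only be delivered to the face of the oxolanone cis to C4, because the trans-bridged bicycle is unattainable, and C9 keeps its configuration because it stays tied to C6 through its second oxygen. The step needs the [1,2]-shift of C9 to win over 1,2-hydride migration from the C10 methyl group, over [1,4]-migration to the enolate oxygen and over migration of C3; fast five-membered ylide formation, the doubly stabilised migrating carbon and the electron-poor copper catalyst should secure this.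

Step 13
Reactants: 18 ring-expanded oxolan-3-one
Product: 20 furan-3(2H)-one (C2=C3; furan and C6–O–C9 bridge retained), via trimethylsilyl enol ether 19 (not isolated)
Conditions: LiN(SiMe3)2, Me3SiCl, THF, −78 °C; then Pd(OAc)2 (1.1 equiv), MeCN, rt
Reagents that add atoms: none
Why: Saegusa–Ito dehydrogenation: only C2 can be enolised, and syn β-hydride elimination of the C3 hydrogen, which lies on the open face of the oxolanone, gives the furan-3(2H)-one and erases the temporary C3 stereocentre.

Step 14
Reactants: 20 furan-3(2H)-one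
Product: 21 butenolide (C12 lactone carbonyl; H on C8; C13–OSiPh2t-Bu; C6–O–C9 bridge retained)
Conditions: CH3CO3H, NaOAc, CH2Cl2, 0 °C to rt
Reagents that add atoms: peracetic acid, CC(=O)OO
Why: Peracid oxidation of a 2-silylfuran (ipso attack, 1,2-shift of silicon from carbon to oxygen, protodesilylation of the 2-silyloxyfuran) places the carbonyl at C12 and hydrogen at C8 regiospecifically; C8 forms unselectively, which is irrelevant.

Step 15
Reactants: 21 butenolide (C13 silyl ether)
Product: 22 butenolide with free C13 hydroxyl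
Conditions: HF·pyridine, pyridine, THF, 0 °C to rt
Reagents that add atoms: none
Why: Fluoride cleavage of the silyl ether under acidic, non-eliminating conditions, so that no leaving group sits on C13 when the dienolate is formed in step 16.

Step 16
Reactants: 22 butenolide with free C13 hydroxyl
Product: 23 6,13-diol with the C8=C9 enol lactone (the target lacking its two acyl groups)
Conditions: DBU (1.2 equiv), CH2Cl2, 0 °C to rt; pH 7 buffer
Reagents that add atoms: none
Why: Vinylogous E1cB elimination: deprotonation at C8 gives the 2-oxidofuran, which expels the strained bridging C9–O bond as the C6 alkoxide and forms the C8=C9 olefin with the only geometry the nine-membered ring allows (C7 and C10 cis).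

Step 17
Reactants: 23 6,13-diol
Product: 24 13-acetate with free C6 hydroxyl
Conditions: AcCl (1.05 equiv), 2,4,6-collidine, CH2Cl2, −78 °C
Reagents that add atoms: acetyl chloride, CC(=O)Cl
Why: Kinetic, chemoselective acetylation of the unhindered primary allylic hydroxyl in preference to the secondary C6 hydroxyl at low temperature.

**Side chain**

Step 18
Reactants: 25 4-methylfuran-2(5H)-one
Product: 26 sodium (Z)-4-hydroxy-3-methylbut-2-enoate
Conditions: NaOH (1.0 equiv), H2O, 0 °C to rt; lyophilise
Reagents that add atoms: sodium hydroxide, [Na+].[OH-]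
Why: Saponification of the butenolide; the Z geometry is fixed by the ring of the starting material.

Step 19
Reactants: 26 sodium (Z)-4-hydroxy-3-methylbut-2-enoate
Product: 28 (Z)-4-{[tert-butyl(dimethyl)silyl]oxy}-3-methylbut-2-enoic acid, via bis-silyl compound 27 (not isolated)
Conditions: t-BuMe2SiCl (2.5 equiv), imidazole, DMF, rt; then K2CO3 (cat.), MeOH/THF/H2O, 0 °C; pH 5 buffer
Reagents that add atoms: tert-butyl(chloro)dimethylsilane, CC(C)(C)[Si](C)(C)Cl
Why: Silylation of the hydroxyl and the carboxylate, then selective solvolysis of the far more labile silyl ester; the silyl ether prevents relactonisation.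

**Completion**

Step 20
Reactants: 24 13-acetate with free C6 hydroxyl; 28 (Z)-4-{[tert-butyl(dimethyl)silyl]oxy}-3-methylbut-2-enoic acid
Product: 30 silyl-protected target (C6 ester carrying the silyl ether), via Yamaguchi mixed anhydride 29 (not isolated)
Conditions: 28, 2,4,6-trichlorobenzoyl chloride, Et3N, THF, rt; then 24, DMAP, toluene, rt
Reagents that add atoms: none
Why: Yamaguchi esterification of the secondary C6 alcohol through the mixed aroyl anhydride; no stereocentre is affected and the trisubstituted Z-olefin has no α-hydrogen through which it could isomerise.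

Step 21
Reactants: 30 silyl-protected target
Product: 31 CNP0269057.1
Conditions: HF·pyridine, pyridine, THF, 0 °C
Reagents that add atoms: none
Why: Buffered fluoride desilylation of the primary silyl ether, which should leave the acetate, the enol lactone and the furanone intact.

**Compound list**

1 | 3,4-dibromofuran | Brc1cocc1Br | starting material
2 | (4-bromofuran-3-yl)methanol | OCc1cocc1Br | intermediate
3 | [(4-bromofuran-3-yl)methoxy](tert-butyl)diphenylsilane | CC(C)(C)[Si](OCc1cocc1Br)(c1ccccc1)c1ccccc1 | intermediate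
4 | lithium [3-bromo-4-({[tert-butyl(diphenyl)silyl]oxy}methyl)furan-2-yl](dimethylamino)methanolate | [Li+].CN(C)C([O-])c1occ(CO[Si](c2ccccc2)(c2ccccc2)C(C)(C)C)c1Br | intermediate (not isolated)
5 | 3-bromo-4-({[tert-butyl(diphenyl)silyl]oxy}methyl)-5-(trimethylsilyl)furan-2-carbaldehyde | O=Cc1oc([Si](C)(C)C)c(CO[Si](c2ccccc2)(c2ccccc2)C(C)(C)C)c1Br | intermediate
6 | {[4-bromo-5-(dimethoxymethyl)-2-(trimethylsilyl)furan-3-yl]methoxy}(tert-butyl)diphenylsilane | COC(OC)c1oc([Si](C)(C)C)c(CO[Si](c2ccccc2)(c2ccccc2)C(C)(C)C)c1Br | intermediate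
7 | acrolein | C=CC=O | starting material
8 | (Z)-crotylboronic acid pinacol ester | C/C=C\CB1OC(C)(C)C(C)(C)O1 | starting material
9 | (3S,4S)-4-methylhexa-1,5-dien-3-ol | C=C[C@H](O)[C@@H](C)C=C | intermediate
10 | (3S,4S)-4-methylhexane-1,3,6-triol | OCC[C@H](O)[C@@H](C)CCO | intermediate
11 | 2-[(2S,3S)-3-methyl-5-oxooxolan-2-yl]acetic acid | OC(=O)C[C@@H]1OC(=O)C[C@@H]1C | intermediate
12 | (3S,4S)-6-[2-(dimethoxymethyl)-4-({[tert-butyl(diphenyl)silyl]oxy}methyl)-5-(trimethylsilyl)furan-3-yl]-3-hydroxy-4-methyl-6-oxohexanoic acid | COC(OC)c1oc([Si](C)(C)C)c(CO[Si](c2ccccc2)(c2ccccc2)C(C)(C)C)c1C(=O)C[C@H](C)[C@@H](O)CC(=O)O | intermediate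
13 | (3S,4S,6S)-6-[2-(dimethoxymethyl)-4-({[tert-butyl(diphenyl)silyl]oxy}methyl)-5-(trimethylsilyl)furan-3-yl]-3,6-dihydroxy-4-methylhexanoic acid | COC(OC)c1oc([Si](C)(C)C)c(CO[Si](c2ccccc2)(c2ccccc2)C(C)(C)C)c1[C@@H](O)C[C@H](C)[C@@H](O)CC(=O)O | intermediate
14 | bicyclic acetal acid: C9 (on furan C8) bonded to O–C3 and O–C6, CH2CO2H on C3, C3 S, C4 S, C6 S, C9 cis-bridged; furan carries CH2OSiPh2t-Bu (C13) and SiMe3 (C12) | CC(C)(C)[Si](c1ccccc1)(c1ccccc1)OCc1c([Si](C)(C)C)oc2c1[C@@H]3C[C@H](C)[C@H](CC(=O)O)O[C@H]2O3 | intermediate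
15 | mixed isobutyl carbonic anhydride of 14 | CC(C)(C)[Si](c1ccccc1)(c1ccccc1)OCc1c([Si](C)(C)C)oc2c1[C@@H]3C[C@H](C)[C@H](CC(=O)OC(=O)OCC(C)C)O[C@H]2O3 | intermediate (not isolated)
16 | α-diazo ethyl ketone: as 14 with CH2C(=O)C(=N2)CH3 on C3 | CC(C)(C)[Si](c1ccccc1)(c1ccccc1)OCc1c([Si](C)(C)C)oc2c1[C@@H]3C[C@H](C)[C@H](CC(=O)C(C)=[N+]=[N-])O[C@H]2O3 | intermediate
17 | bicyclic oxonium ylide: O+ bonded to C3, C9 and carbanionic C10 (configuration at oxygen not defined) | CC(C)(C)[Si](c1ccccc1)(c1ccccc1)OCc1c([Si](C)(C)C)oc2c1[C@@H]3C[C@H](C)[C@@H]4CC(=O)[C-](C)[O+]4[C@H]2O3 | intermediate (not isolated)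
18 | ring-expanded oxolan-3-one: O bridges C3 and C10 of the nine-membered ring, C1 ketone, C10 S with methyl, C3 S, C4 S, C6 S, C6–O–C9 bridge, C4 (on C3) and C9 (on C10) cis | CC(C)(C)[Si](c1ccccc1)(c1ccccc1)OCc1c([Si](C)(C)C)oc2c1[C@@H]3C[C@H](C)[C@@H]4CC(=O)[C@@](C)(O4)[C@H]2O3 | intermediate
19 | trimethylsilyl enol ether of 18 (C1(OSiMe3)=C2) | CC(C)(C)[Si](c1ccccc1)(c1ccccc1)OCc1c([Si](C)(C)C)oc2c1[C@@H]3C[C@H](C)[C@@H]4C=C(O[Si](C)(C)C)[C@@](C)(O4)[C@H]2O3 | intermediate (not isolated)
20 | furan-3(2H)-one: as 18 with C2=C3 | CC(C)(C)[Si](c1ccccc1)(c1ccccc1)OCc1c([Si](C)(C)C)oc2c1[C@@H]3C[C@H](C)C4=CC(=O)[C@@](C)(O4)[C@H]2O3 | intermediate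
21 | butenolide: C12 lactone carbonyl, C7=C11, H on C8 (epimer mixture), C13–OSiPh2t-Bu, C6–O–C9 bridge | CC(C)(C)[Si](c1ccccc1)(c1ccccc1)OCC1=C2[C@@H]3C[C@H](C)C4=CC(=O)[C@@](C)(O4)[C@@H](O3)C2OC1=O | intermediate
22 | butenolide with free C13 hydroxyl | OCC1=C2[C@@H]3C[C@H](C)C4=CC(=O)[C@@](C)(O4)[C@@H](O3)C2OC1=O | intermediate
23 | (4S,6S,10S)-6,13-dihydroxy-1-oxo-3,10-epoxygermacra-2,7(11),8-trien-12,8-olide | OCC1=C2/C(=C\[C@]3(C)OC(=CC3=O)[C@@H](C)C[C@@H]2O)OC1=O | intermediate
24 | (4S,6S,10S)-13-acetoxy-6-hydroxy-1-oxo-3,10-epoxygermacra-2,7(11),8-trien-12,8-olide | CC(=O)OCC1=C2/C(=C\[C@]3(C)OC(=CC3=O)[C@@H](C)C[C@@H]2O)OC1=O | intermediate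
25 | 4-methylfuran-2(5H)-one | CC1=CC(=O)OC1 | starting material
26 | sodium (Z)-4-hydroxy-3-methylbut-2-enoate | [Na+].[O-]C(=O)/C=C(/C)CO | intermediate
27 | tert-butyldimethylsilyl (Z)-4-{[tert-butyl(dimethyl)silyl]oxy}-3-methylbut-2-enoate | CC(C)(C)[Si](C)(C)OC(=O)/C=C(/C)CO[Si](C)(C)C(C)(C)C | intermediate (not isolated)
28 | (Z)-4-{[tert-butyl(dimethyl)silyl]oxy}-3-methylbut-2-enoic acid | OC(=O)/C=C(/C)CO[Si](C)(C)C(C)(C)C | intermediate
29 | mixed anhydride of 28 with 2,4,6-trichlorobenzoic acid | O=C(OC(=O)c1c(Cl)cc(Cl)cc1Cl)/C=C(/C)CO[Si](C)(C)C(C)(C)C | intermediate (not isolated)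
30 | silyl-protected target: 24 esterified at O6 with 28 | CC(=O)OCC1=C2/C(=C\[C@]3(C)OC(=CC3=O)[C@@H](C)C[C@@H]2OC(=O)/C=C(/C)CO[Si](C)(C)C(C)(C)C)OC1=O | intermediate
31 | CNP0269057.1, (4S,6S,10S)-13-acetoxy-1-oxo-3,10-epoxygermacra-2,7(11),8-trien-12,8-olid-6-yl (Z)-4-hydroxy-3-methylbut-2-enoate | CC(=O)OCC1=C2/C(=C\[C@]3(C)OC(=CC3=O)[C@@H](C)C[C@@H]2OC(=O)/C=C(/C)CO)OC1=O | target

**Step count.** Total: 21 steps. Longest linear sequence: 16 steps (steps 1–4, 8–17, 20, 21).

**Steps most likely to fail**

1. Step 12 (ring-expanding Stevens shift). What may go wrong: 1,2-hydride migration from the methyl group to the carbenoid carbon, or migration of C9 to the enolate oxygen, may outrun the [1,2]-shift to C10. Fallback, from 14 back to 20: the methyl group is introduced after the ring expansion. Acid 14 would be converted (i-BuOCOCl, Et3N; then CH2N2) into the terminal diazo ketone F1, which cannot undergo hydride migration. The same copper-catalysed ylide formation and [1,2]-shift should give the C10-unsubstituted oxolanone F2. Saegusa–Ito dehydrogenation as in step 13 should give the C10-unsubstituted furanone F3. Deprotonation at C10 with LiN(SiMe3)2 and alkylation with MeI should place the methyl group in the only open position of the bridged ring and give 20.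

2. Step 10 (bicyclic acetal formation). What may go wrong: the carboxyl group may capture the oxocarbenium ion (acyloxy acetal formation with the C3 oxygen), or closure of the bridging seven-membered acetal ring may stay incomplete. Fallback, from 13 back to 14: the acid is masked first. Esterification of 13 (Me3SiCHN2, MeOH/toluene) should give the methyl ester F4; acetalisation under the conditions of step 10 should give the bicyclic acetal methyl ester F5; saponification (LiOH, THF/H2O) should return 14.

3. Step 16 (base-induced opening of the C6–O–C9 bridge). What may go wrong: expulsion of an alkoxide from the stabilised dienolate may be slow, or the C6 alkoxide may add back to C9. Fallback, from 21 back to 23: the bridge is opened by acid-side ionisation instead. Silylation of 21 (i-Pr3SiOTf, Et3N) should give the 2-silyloxyfuran F6; BF3·OEt2 at −78 °C should ionise the C9–O bond with assistance from the silyloxyfuran and, after aqueous work-up, give the C13 silyl ether C6 alcohol F7; HF·pyridine should then give 23.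

Further compounds
F1 | step 12 | terminal diazo ketone (14 with CH2C(=O)CHN2 on C3) | CC(C)(C)[Si](c1ccccc1)(c1ccccc1)OCc1c([Si](C)(C)C)oc2c1[C@@H]3C[C@H](C)[C@H](CC(=O)C=[N+]=[N-])O[C@H]2O3
F2 | step 12 | C10-unsubstituted oxolanone (18 with H in place of the C10 methyl) | CC(C)(C)[Si](c1ccccc1)(c1ccccc1)OCc1c([Si](C)(C)C)oc2c1[C@@H]3C[C@H](C)[C@@H]4CC(=O)[C@@H](O4)[C@H]2O3
F3 | step 12 | C10-unsubstituted furanone (20 with H in place of the C10 methyl) | CC(C)(C)[Si](c1ccccc1)(c1ccccc1)OCc1c([Si](C)(C)C)oc2c1[C@@H]3C[C@H](C)C4=CC(=O)[C@@H](O4)[C@H]2O3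
F4 | step 10 | methyl ester of 13 | COC(OC)c1oc([Si](C)(C)C)c(CO[Si](c2ccccc2)(c2ccccc2)C(C)(C)C)c1[C@@H](O)C[C@H](C)[C@@H](O)CC(=O)OC
F5 | step 10 | bicyclic acetal methyl ester (methyl ester of 14) | CC(C)(C)[Si](c1ccccc1)(c1ccccc1)OCc1c([Si](C)(C)C)oc2c1[C@@H]3C[C@H](C)[C@H](CC(=O)OC)O[C@H]2O3
F6 | step 16 | 2-(triisopropylsilyloxy)furan derived from 21 | CC(C)(C)[Si](c1ccccc1)(c1ccccc1)OCc1c(O[Si](C(C)C)(C(C)C)C(C)C)oc2c1[C@@H]3C[C@H](C)C4=CC(=O)[C@@](C)(O4)[C@H]2O3
F7 | step 16 | C13 silyl ether C6 alcohol (23 with O13–SiPh2t-Bu) | CC(C)(C)[Si](c1ccccc1)(c1ccccc1)OCC1=C2/C(=C\[C@]3(C)OC(=CC3=O)[C@@H](C)C[C@@H]2O)OC1=O
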